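**Strategy.** The cross-conjugated dienone (ring C) is locally symmetric: its carbonyl carbon C4' is flanked by two identical C(OMe)=CH arms (C3'=C2' and C5'=C6') that converge on the spiro carbon C9, which is therefore not a stereocentre. Everything rests on cutting both C4'–C(OMe) bonds. In the key step a 9,9-bis[(E)-2-methoxyvinyl]benzocycloheptenol is lithiated at both enol-ether α-carbons and the 1,5-dilithio-1,4-diene is stitched with the one-carbon electrophile Me2NCOCl; the second, intramolecular acylation closes ring C and gives the target directly. The precursor comes from a Hurtley arylation, ring-closing metathesis and an asymmetric methyl conjugate addition–methylation.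

Key step: step 13

Remark: the absolute sense of the copper-catalysed methyl addition in step 5 cannot be predicted with certainty for this benzo-fused enone; the ligand enantiomer that gives (7R) is the one used.

Atom labels follow the benzo[7]annulene numbering (C5 carbinol, C6 and C7 methyl-bearing, C8 methylene, C9 spiro) and primed locants for ring C (C1' = C9).

**Step 1**
Reactants: 1 2-bromo-3,4,5-trimethoxybenzoic acid; 2 dimethyl malonate
Product: 3 2-[bis(methoxycarbonyl)methyl]-3,4,5-trimethoxybenzoic acid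
Conditions: NaH (3 equiv), CuBr (10 mol %), dimethyl malonate as solvent, 70 °C; then aq. HCl
Reagents that add atoms: none
Why: Hurtley reaction, in which the ortho-carboxylate directs copper-catalysed replacement of the aryl bromide by sodiomalonate, so the aryl–C9 bond forms next to the methoxy group.

**Step 2**
Reactants: 3 2-[bis(methoxycarbonyl)methyl]-3,4,5-trimethoxybenzoic acid
Product: 4 2-[1,1-bis(methoxycarbonyl)but-3-en-1-yl]-3,4,5-trimethoxybenzoic acid
Conditions: NaH (2.2 equiv), THF, 0 °C; allyl bromide (1.05 equiv), 0 °C → rt; then aq. HCl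
Reagents that add atoms: allyl bromide, C=CCBr
Why: malonic ester C-alkylation of the carboxylate/malonate dianion, in which the soft malonate carbanion should outcompete the sodium carboxylate in THF and make C9 quaternary with two identical ester arms.

**Step 3**
Reactants: 4 2-[1,1-bis(methoxycarbonyl)but-3-en-1-yl]-3,4,5-trimethoxybenzoic acid
Product: 6 dimethyl 2-(6-acryloyl-2,3,4-trimethoxyphenyl)-2-allylmalonate, via acid chloride 5 (not isolated)
Conditions: (COCl)2, DMF (cat.), CH2Cl2, 0 °C → rt, evaporate; then Bu3SnCH=CH2, PdCl2(PPh3)2 (3 mol %), BHT, toluene, 50 °C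
Reagents that add atoms: tributyl(vinyl)stannane, C=C[Sn](CCCC)(CCCC)CCCC; oxalyl chloride, ClC(=O)C(=O)Cl (chlorine of 5 only)
Why: Stille acylation of the aroyl chloride with a vinylstannane should give the aryl vinyl ketone under neutral conditions that leave the hindered malonate esters and the allyl group untouched.

**Step 4**
Reactants: 6 dimethyl 2-(6-acryloyl-2,3,4-trimethoxyphenyl)-2-allylmalonate
Product: 7 dimethyl 1,2,3-trimethoxy-5-oxo-5,8-dihydro-9H-benzo[7]annulene-9,9-dicarboxylate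
Conditions: second-generation Grubbs catalyst RuCl2(=CHPh)(PCy3)(H2IMes) (5 mol %), CH2Cl2 (5 mM), 40 °C
Reagents that add atoms: none
Why: ring-closing metathesis between the enone and the terminal olefin should close the benzo-fused seven-membered ring as the conjugated C6=C7 enone with loss of ethene.

**Step 5**
Reactants: 7 dimethyl 1,2,3-trimethoxy-5-oxo-5,8-dihydro-9H-benzo[7]annulene-9,9-dicarboxylate
Product: 9 dimethyl (6S,7R)-1,2,3-trimethoxy-6,7-dimethyl-5-oxo-5,6,7,8-tetrahydro-9H-benzo[7]annulene-9,9-dicarboxylate, via magnesium enolate 8 (not isolated)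
Conditions: MeMgBr (1.2 equiv), CuBr·SMe2 (5 mol %), 1-[2-(diphenylphosphino)ferrocenyl]ethyldicyclohexylphosphine (6 mol %; the Josiphos enantiomer that delivers the (7R)-enolate), t-BuOMe, –78 °C; then MeI (5 equiv), DMPU, –78 → 0 °C
Reagents that add atoms: methylmagnesium bromide, C[Mg]Br; iodomethane, CI
Why: copper-catalysed asymmetric conjugate addition of the Grignard reagent sets C7 under ligand control, and the regiodefined magnesium enolate is then methylated anti to the new C7 methyl (tandem conjugate addition–enolate alkylation), which should give the trans-6,7-dimethyl ketone.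

**Step 6**
Reactants: 9 dimethyl (6S,7R)-1,2,3-trimethoxy-6,7-dimethyl-5-oxo-5,6,7,8-tetrahydro-9H-benzo[7]annulene-9,9-dicarboxylate
Product: 10 dimethyl (5R,6S,7R)-5-hydroxy-1,2,3-trimethoxy-6,7-dimethyl-5,6,7,8-tetrahydro-9H-benzo[7]annulene-9,9-dicarboxylate
Conditions: (S)-2-methyl-CBS-oxazaborolidine (0.5 equiv), BH3·SMe2, THF, –20 °C; MeOH quench
Reagents that add atoms: none
Why: Corey–Bakshi–Shibata reduction, in which the aryl group acts as the large substituent so that the (S)-oxazaborolidine should deliver hydride to give the 5R carbinol (trans to the C6 methyl) under reagent control.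

**Step 7**
Reactants: 10 dimethyl (5R,6S,7R)-5-hydroxy-1,2,3-trimethoxy-6,7-dimethyl-5,6,7,8-tetrahydro-9H-benzo[7]annulene-9,9-dicarboxylate
Product: 11 dimethyl (5R,6S,7R)-5-[(tert-butyldimethylsilyl)oxy]-1,2,3-trimethoxy-6,7-dimethyl-5,6,7,8-tetrahydro-9H-benzo[7]annulene-9,9-dicarboxylate
Conditions: TBSOTf, 2,6-lutidine, CH2Cl2, –78 → 0 °C (directly after step 6)
Reagents that add atoms: tert-butyldimethylsilyl trifluoromethanesulfonate, CC(C)(C)[Si](C)(C)OS(=O)(=O)C(F)(F)F
Why: O-silylation with the silyl triflate should protect the hindered benzylic carbinol before it can lactonise onto a C9 ester and before the later oxidation.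

**Step 8**
Reactants: 11 dimethyl (5R,6S,7R)-5-[(tert-butyldimethylsilyl)oxy]-1,2,3-trimethoxy-6,7-dimethyl-5,6,7,8-tetrahydro-9H-benzo[7]annulene-9,9-dicarboxylate
Product: 12 [(5R,6S,7R)-5-[(tert-butyldimethylsilyl)oxy]-1,2,3-trimethoxy-6,7-dimethyl-5,6,7,8-tetrahydro-9H-benzo[7]annulene-9,9-diyl]dimethanol
Conditions: LiAlH4, THF, 0 °C → rt
Reagents that add atoms: none
Why: LiAlH4 ester reduction should convert both neopentyl esters into the 1,3-diol while the silyl and aryl ethers are inert.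

**Step 9**
Reactants: 12 [(5R,6S,7R)-5-[(tert-butyldimethylsilyl)oxy]-1,2,3-trimethoxy-6,7-dimethyl-5,6,7,8-tetrahydro-9H-benzo[7]annulene-9,9-diyl]dimethanol
Product: 13 (5R,6S,7R)-5-[(tert-butyldimethylsilyl)oxy]-1,2,3-trimethoxy-6,7-dimethyl-5,6,7,8-tetrahydro-9H-benzo[7]annulene-9,9-dicarbaldehyde
Conditions: (COCl)2, DMSO, CH2Cl2, –78 °C; Et3N, –78 → 0 °C
Reagents that add atoms: none
Why: Swern oxidation activates both primary alcohols before base is added, so no β-hydroxy aldehyde should persist to undergo retro-aldol cleavage, and the dialdehyde formed cannot enolise.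

**Step 10**
Reactants: 13 (5R,6S,7R)-5-[(tert-butyldimethylsilyl)oxy]-1,2,3-trimethoxy-6,7-dimethyl-5,6,7,8-tetrahydro-9H-benzo[7]annulene-9,9-dicarbaldehyde
Product: 14 2,2'-{[(5R,6S,7R)-5-[(tert-butyldimethylsilyl)oxy]-1,2,3-trimethoxy-6,7-dimethyl-5,6,7,8-tetrahydro-9H-benzo[7]annulene-9,9-diyl]bis[(E)-ethene-2,1-diyl]}bis(4,4,5,5-tetramethyl-1,3,2-dioxaborolane)
Conditions: Cl2CHB(pin) (4 equiv), CrCl2 (16 equiv), LiI (8 equiv), THF, rt
Reagents that add atoms: 2-(dichloromethyl)-4,4,5,5-tetramethyl-1,3,2-dioxaborolane, ClC(Cl)B1OC(C)(C)C(C)(C)O1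
Why: Takai–Utimoto olefination, in which the geminal dichromium boryl reagent adds to each aldehyde and eliminates to the (E)-alkenylboronate, should fix the olefin geometry that the key step requires.

**Step 11**
Reactants: 14 the bis[(E)-alkenylboronate] of step 10
Product: 15 tert-butyl{[(5R,6S,7R)-1,2,3-trimethoxy-9,9-bis[(E)-2-methoxyethenyl]-6,7-dimethyl-6,7,8,9-tetrahydro-5H-benzo[7]annulen-5-yl]oxy}dimethylsilane
Conditions: Cu(OAc)2 (4 equiv), Et3N (8 equiv), MeOH, 4 Å MS, air, rt
Reagents that add atoms: methanol, CO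
Why: Chan–Lam–Evans oxidative C–O coupling of alkenylboronates with an alcohol proceeds with retention of olefin geometry and should give the (E,E)-bis(enol ether).

**Step 12**
Reactants: 15 tert-butyl{[(5R,6S,7R)-1,2,3-trimethoxy-9,9-bis[(E)-2-methoxyethenyl]-6,7-dimethyl-6,7,8,9-tetrahydro-5H-benzo[7]annulen-5-yl]oxy}dimethylsilane
Product: 16 (5R,6S,7R)-1,2,3-trimethoxy-9,9-bis[(E)-2-methoxyethenyl]-6,7-dimethyl-6,7,8,9-tetrahydro-5H-benzo[7]annulen-5-ol
Conditions: Bu4NF, THF, 0 °C → rt
Reagents that add atoms: none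
Why: fluoride-mediated desilylation under non-acidic conditions should spare the acid-labile enol ethers and free the carbinol, which in the key step is masked as its lithium alkoxide so that no silyl migration to a benzylic carbanion can occur.

**Step 13**
Reactants: 16 (5R,6S,7R)-1,2,3-trimethoxy-9,9-bis[(E)-2-methoxyethenyl]-6,7-dimethyl-6,7,8,9-tetrahydro-5H-benzo[7]annulen-5-ol
Product: 19 (5R,6S,7R)-5-hydroxy-1,2,3,3',5'-pentamethoxy-6,7-dimethyl-5,6,7,8-tetrahydrospiro[benzo[7]annulene-9,1'-cyclohexa[2,5]dien]-4'-one (target), via trilithio dienyl alkoxide 17 (not isolated), via lithium hemiaminal 18 (not isolated)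
Conditions: t-BuLi (3.1 equiv), THF, –78 → –30 °C; Me2NCOCl (1.0 equiv, slow addition, high dilution), –78 °C → rt; aq. NH4Cl
Reagents that add atoms: N,N-dimethylcarbamoyl chloride, CN(C)C(=O)Cl; tert-butyllithium, CC(C)(C)[Li] (lithium of 17 and 18 only)
Why: After O-lithiation, t-BuLi removes the two vinylic hydrogens α to oxygen (directed by the methoxy oxygen; C9 is quaternary, so there is no allylic hydrogen), and because both enol ethers are E the two C–Li bonds of the resulting 1,5-dilithio-1,4-diene lie cis to C9; one vinyllithium displaces chloride from Me2NCOCl to give an α-methoxyacrylamide, the other adds to that amide carbonyl to form the C4'(=O)–C3'(OMe) bond and ring C, and the lithium hemiaminal holds the carbonyl masked until aqueous quench releases dimethylamine and the dienone. The closest known reaction types are the acylation of α-alkoxyvinyllithiums by amides and the cyclising double acylation of 1,n-dilithio compounds by Me2NCOCl or CO2 (fluorenones from 2,2'-dilithiobiaryls, cyclopentadienones from 1,4-dilithio-1,3-dienes). Ring C closes by a 6-exo-trig addition to the amide C=O. No stereocentre is formed, because the spiro carbon carries two identical arms, and C5–C7 are not touched (the adjacent alkoxide protects C5–H from deprotonation). The step needs vinylic α-lithiation to beat lithiation of the lone aryl C–H ortho to methoxy, and ring closure to beat a second intermolecular acylation or O-carbamoylation; the higher kinetic acidity of enol-ether α-hydrogens at low temperature, the cis arrangement of the two C–Li bonds, and slow addition of exactly one equivalent of electrophile should secure both.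

**Compound list**
1 | 2-bromo-3,4,5-trimethoxybenzoic acid | COc1cc(C(=O)O)c(Br)c(OC)c1OC | starting material
2 | dimethyl malonate | COC(=O)CC(=O)OC | starting material
3 | 2-[bis(methoxycarbonyl)methyl]-3,4,5-trimethoxybenzoic acid | COC(=O)C(C(=O)OC)c1c(OC)c(OC)c(OC)cc1C(=O)O | intermediate
4 | 2-[1,1-bis(methoxycarbonyl)but-3-en-1-yl]-3,4,5-trimethoxybenzoic acid | COC(=O)C(CC=C)(C(=O)OC)c1c(OC)c(OC)c(OC)cc1C(=O)O | intermediate
5 | dimethyl 2-allyl-2-[6-(chlorocarbonyl)-2,3,4-trimethoxyphenyl]malonate | COC(=O)C(CC=C)(C(=O)OC)c1c(OC)c(OC)c(OC)cc1C(=O)Cl | intermediate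
6 | dimethyl 2-(6-acryloyl-2,3,4-trimethoxyphenyl)-2-allylmalonate | COC(=O)C(CC=C)(C(=O)OC)c1c(OC)c(OC)c(OC)cc1C(=O)C=C | intermediate
7 | dimethyl 1,2,3-trimethoxy-5-oxo-5,8-dihydro-9H-benzo[7]annulene-9,9-dicarboxylate | COC(=O)C1(C(=O)OC)CC=CC(=O)c2cc(OC)c(OC)c(OC)c21 | intermediate
8 | dimethyl (7R)-5-[(bromomagnesio)oxy]-1,2,3-trimethoxy-7-methyl-7,8-dihydro-9H-benzo[7]annulene-9,9-dicarboxylate (magnesium enolate) | COC(=O)C1(C(=O)OC)C[C@@H](C)C=C(O[Mg]Br)c2cc(OC)c(OC)c(OC)c21 | intermediate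
9 | dimethyl (6S,7R)-1,2,3-trimethoxy-6,7-dimethyl-5-oxo-5,6,7,8-tetrahydro-9H-benzo[7]annulene-9,9-dicarboxylate | COC(=O)C1(C(=O)OC)C[C@@H](C)[C@H](C)C(=O)c2cc(OC)c(OC)c(OC)c21 | intermediate
10 | dimethyl (5R,6S,7R)-5-hydroxy-1,2,3-trimethoxy-6,7-dimethyl-5,6,7,8-tetrahydro-9H-benzo[7]annulene-9,9-dicarboxylate | COC(=O)C1(C(=O)OC)C[C@@H](C)[C@H](C)[C@@H](O)c2cc(OC)c(OC)c(OC)c21 | intermediate
11 | dimethyl (5R,6S,7R)-5-[(tert-butyldimethylsilyl)oxy]-1,2,3-trimethoxy-6,7-dimethyl-5,6,7,8-tetrahydro-9H-benzo[7]annulene-9,9-dicarboxylate | COC(=O)C1(C(=O)OC)C[C@@H](C)[C@H](C)[C@@H](O[Si](C)(C)C(C)(C)C)c2cc(OC)c(OC)c(OC)c21 | intermediate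
12 | [(5R,6S,7R)-5-[(tert-butyldimethylsilyl)oxy]-1,2,3-trimethoxy-6,7-dimethyl-5,6,7,8-tetrahydro-9H-benzo[7]annulene-9,9-diyl]dimethanol | OCC1(CO)C[C@@H](C)[C@H](C)[C@@H](O[Si](C)(C)C(C)(C)C)c2cc(OC)c(OC)c(OC)c21 | intermediate
13 | (5R,6S,7R)-5-[(tert-butyldimethylsilyl)oxy]-1,2,3-trimethoxy-6,7-dimethyl-5,6,7,8-tetrahydro-9H-benzo[7]annulene-9,9-dicarbaldehyde | O=CC1(C=O)C[C@@H](C)[C@H](C)[C@@H](O[Si](C)(C)C(C)(C)C)c2cc(OC)c(OC)c(OC)c21 | intermediate
14 | 2,2'-{[(5R,6S,7R)-5-[(tert-butyldimethylsilyl)oxy]-1,2,3-trimethoxy-6,7-dimethyl-5,6,7,8-tetrahydro-9H-benzo[7]annulene-9,9-diyl]bis[(E)-ethene-2,1-diyl]}bis(4,4,5,5-tetramethyl-1,3,2-dioxaborolane) | CC1(C)OB(OC1(C)C)/C=C/C2(/C=C/B3OC(C)(C)C(C)(C)O3)C[C@@H](C)[C@H](C)[C@@H](O[Si](C)(C)C(C)(C)C)c4cc(OC)c(OC)c(OC)c42 | intermediate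
15 | tert-butyl{[(5R,6S,7R)-1,2,3-trimethoxy-9,9-bis[(E)-2-methoxyethenyl]-6,7-dimethyl-6,7,8,9-tetrahydro-5H-benzo[7]annulen-5-yl]oxy}dimethylsilane | CO/C=C/C1(/C=C/OC)C[C@@H](C)[C@H](C)[C@@H](O[Si](C)(C)C(C)(C)C)c2cc(OC)c(OC)c(OC)c21 | intermediate
16 | (5R,6S,7R)-1,2,3-trimethoxy-9,9-bis[(E)-2-methoxyethenyl]-6,7-dimethyl-6,7,8,9-tetrahydro-5H-benzo[7]annulen-5-ol | CO/C=C/C1(/C=C/OC)C[C@@H](C)[C@H](C)[C@@H](O)c2cc(OC)c(OC)c(OC)c21 | intermediate
17 | lithium (5R,6S,7R)-9,9-bis[(E)-2-lithio-2-methoxyethenyl]-1,2,3-trimethoxy-6,7-dimethyl-6,7,8,9-tetrahydro-5H-benzo[7]annulen-5-olate | CO/C([Li])=C/C1(/C=C(/OC)[Li])C[C@@H](C)[C@H](C)[C@@H](O[Li])c2cc(OC)c(OC)c(OC)c21 | intermediate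
18 | dilithium (5R,6S,7R)-4'-(dimethylamino)-1,2,3,3',5'-pentamethoxy-6,7-dimethyl-5,6,7,8-tetrahydrospiro[benzo[7]annulene-9,1'-cyclohexa[2,5]diene]-4',5-bis(olate) (both isomers at C4') | COC1=CC2(C=C(OC)C1(O[Li])N(C)C)C[C@@H](C)[C@H](C)[C@@H](O[Li])c1cc(OC)c(OC)c(OC)c12 | intermediate
19 | (5R,6S,7R)-5-hydroxy-1,2,3,3',5'-pentamethoxy-6,7-dimethyl-5,6,7,8-tetrahydrospiro[benzo[7]annulene-9,1'-cyclohexa[2,5]dien]-4'-one | COC1=CC2(C=C(OC)C1=O)C[C@@H](C)[C@H](C)[C@@H](O)c1cc(OC)c(OC)c(OC)c12 | target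

**Totals.** 13 steps; the longest linear sequence is 13 steps (the route is fully linear from 1).

**Steps most likely to fail**

Step 13. Deprotonation of the lone aryl C–H ortho to methoxy may compete, the second vinylic lithiation next to the quaternary carbon may be incomplete, or intermolecular acylation (oligomerisation) may outrun ring closure. The fallback sets out from dialdehyde 13 and comes back at target 19, building ring C by condensation instead. Soft enolisation of 1,3-dimethoxypropan-2-one (TiCl4, Et3N, CH2Cl2, –78 °C) in the presence of 13 should give, by double aldol addition, the silyl-protected 2',6'-dihydroxy-3',5'-dimethoxy spiro-cyclohexan-4'-one F1. Mesylation and elimination (MsCl, Et3N, then DBU) should give the silyl-protected spirodienone F2, and Bu4NF buffered with AcOH then gives 19.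

Step 5. Methyl delivery may show poor facial selectivity, the Grignard reagent may add 1,2 to the aryl ketone or the esters, or the magnesium enolate may be trapped incompletely. The fallback sets out from 3 and comes back at 9, setting C7 by hydride delivery instead of methyl delivery.
- C-alkylation of 3 with 3-bromo-2-methylpropene (as in step 2) gives the methallyl acid F3.
- Its acid chloride F4 (oxalyl chloride) is coupled with tributyl(vinyl)stannane as in step 3 to give the methallyl vinyl ketone F5.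
- Ring-closing metathesis gives the 7-methyl enone F6.
- Copper hydride asymmetric conjugate reduction (CuCl, NaOt-Bu, (R)-p-Tol-BINAP or its mirror image, polymethylhydrosiloxane, toluene) should give the (7R)-7-methyl ketone F7.
- Methylation with LiHMDS/MeI anti to the C7 methyl, with base equilibration to the trans isomer if needed, returns 9.

Step 11. Protodeboronation and oxidative homocoupling may outpace C–O bond formation at the two hindered alkenylboronates, with partial loss of olefin geometry. The fallback sets out from 13 and comes back at 15. Takai olefination (CHI3, CrCl2, THF) should give the bis[(E)-2-iodoethenyl] compound F8. Copper-catalysed C–O coupling with methanol (CuI, 3,4,7,8-tetramethyl-1,10-phenanthroline, Cs2CO3, MeOH/toluene, 80 °C), which retains olefin geometry, then gives 15.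

**Further compounds**
F1 | step 13 | (5R,6S,7R)-5-[(tert-butyldimethylsilyl)oxy]-2',6'-dihydroxy-1,2,3,3',5'-pentamethoxy-6,7-dimethyl-5,6,7,8-tetrahydrospiro[benzo[7]annulene-9,1'-cyclohexan]-4'-one (diastereomer mixture at the four new ring carbons) | COC1C(O)C2(C(O)C(OC)C1=O)C[C@@H](C)[C@H](C)[C@@H](O[Si](C)(C)C(C)(C)C)c1cc(OC)c(OC)c(OC)c12
F2 | step 13 | (5R,6S,7R)-5-[(tert-butyldimethylsilyl)oxy]-1,2,3,3',5'-pentamethoxy-6,7-dimethyl-5,6,7,8-tetrahydrospiro[benzo[7]annulene-9,1'-cyclohexa[2,5]dien]-4'-one | COC1=CC2(C=C(OC)C1=O)C[C@@H](C)[C@H](C)[C@@H](O[Si](C)(C)C(C)(C)C)c1cc(OC)c(OC)c(OC)c12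
F3 | step 5 | 2-[1,1-bis(methoxycarbonyl)-3-methylbut-3-en-1-yl]-3,4,5-trimethoxybenzoic acid | COC(=O)C(CC(C)=C)(C(=O)OC)c1c(OC)c(OC)c(OC)cc1C(=O)O
F4 | step 5 | dimethyl 2-[6-(chlorocarbonyl)-2,3,4-trimethoxyphenyl]-2-(2-methylprop-2-en-1-yl)malonate | COC(=O)C(CC(C)=C)(C(=O)OC)c1c(OC)c(OC)c(OC)cc1C(=O)Cl
F5 | step 5 | dimethyl 2-(6-acryloyl-2,3,4-trimethoxyphenyl)-2-(2-methylprop-2-en-1-yl)malonate | COC(=O)C(CC(C)=C)(C(=O)OC)c1c(OC)c(OC)c(OC)cc1C(=O)C=C
F6 | step 5 | dimethyl 1,2,3-trimethoxy-7-methyl-5-oxo-5,8-dihydro-9H-benzo[7]annulene-9,9-dicarboxylate | COC(=O)C1(C(=O)OC)CC(C)=CC(=O)c2cc(OC)c(OC)c(OC)c21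
F7 | step 5 | dimethyl (7R)-1,2,3-trimethoxy-7-methyl-5-oxo-5,6,7,8-tetrahydro-9H-benzo[7]annulene-9,9-dicarboxylate | COC(=O)C1(C(=O)OC)C[C@@H](C)CC(=O)c2cc(OC)c(OC)c(OC)c21
F8 | step 11 | tert-butyl{[(5R,6S,7R)-9,9-bis[(E)-2-iodoethenyl]-1,2,3-trimethoxy-6,7-dimethyl-6,7,8,9-tetrahydro-5H-benzo[7]annulen-5-yl]oxy}dimethylsilane | I/C=C/C1(/C=C/I)C[C@@H](C)[C@H](C)[C@@H](O[Si](C)(C)C(C)(C)C)c2cc(OC)c(OC)c(OC)c21
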